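The runs were computed on assumed constants.

Substrate and partner react slowly, over hours, so a closed flask can be followed reading by reading.

all flasks: partner 0.456 M
- larch: substrate 0.48 M; run made earlier
- maple: substrate 0.96 M; run made earlier
- eta: substrate 0.48 M; plug flow through a tube for 30 h, no back-mixing; time 30 h
- alpha: substrate 0.48 M; a closed flask charged with all of it at once and left for 30 h; time 30 h
- epsilon: substrate 0.48 M (fed, over 24.0 h); a stirred flask in which substrate is dosed at a steady rate over 24.0 h without added volume, worked up at 30 h; time 30 h
- zeta: substrate 0.48 M; a single well-mixed tank run continuously and read at steady state, 30 h in it on average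

| run | time / h | target / % |
|---|---|---|
| larch | 6.00 | 32.3 |
| larch | 12.0 | 33.0 |
| larch | 20.0 | 29.8 |
| larch | 25.0 | 26.6 |
| larch | 30.0 | 25.9 |
| maple | 0.250 | 4.5 |
| maple | 0.417 | 5.9 |
| maple | 0.833 | 11.2 |
| maple | 1.50 | 16.9 |
| maple | 3.00 | 22.7 |

(scatter of a reading: 0.5 percentage points)

- the stated concentrations are those of everything mixed, before any reaction; amounts are the same in each set-up
- the feed brings no volume worth counting
- the earlier runs were made in a closed, stirred flask

* the set-up with the highest amount of target at the outlet or at the end, in percent of the substrate put in ("none" if the first two lie within 2 percentage points) (eta / alpha / epsilon / zeta / none)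
* amount of target at the outlet or at the end, in percent of the substrate put in, eta
* amount of target at the outlet or at the end, in percent of the substrate put in, alpha
* amount of target at the outlet or at the end, in percent of the substrate put in, epsilon
* amount of target at the outlet or at the end, in percent of the substrate put in, zeta

Partner is charged at 0.456 M, less than the 0.48 M of substrate, which makes it the limiting reagent. At one partner per substrate, its balance allows target up to 95.0 % of the substrate. Yet the larch run, which has the recipe of alpha, tops out at a reading of 33.0 % at 12.0 h and then slides.

A step that runs backward as well as forward can stop short of its ceiling, as a reversible enzyme reaction does. My own reckoning therefore treats the peak as a standstill. Let P, A and B be the concentrations of target, substrate and partner. If target is the one sink, the balances are A = cA − P and B = cB − P, where cA and cB are the charges. The reaction quotient Q = P/(A·B) at the larch peak then reads 1.66 L mol⁻¹.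

At 30.0 h in the larch run, the same balances give 1.05 L mol⁻¹, lower than the value read at the peak. If the quotient holds at the value read at the peak, partner is leaving the larch run by some other way, about 0.120 M of it by then. Eta and alpha should repeat the larch reading of 25.9 %.

The forecast gives 26.2 % for eta, 26.2 % for alpha, 21.5 % for epsilon and 20 % for zeta, so its choice is none. On the top two it says: “Plug flow and the closed flask both reproduce the larch batch at 30 h, about 26%, so they tie.”

The flasks give 25.3 % for eta, 25.3 % for alpha, 24.2 % for epsilon and 24.2 % for zeta, so the answer is none.

partner → decomposed reagent (k = 0.0230 h⁻¹); substrate + partner ⇌ isomer of the product (K = 49.0 L mol⁻¹, k = 0.0220 L mol⁻¹ h⁻¹); substrate + partner ⇌ target (K = 2.40 L mol⁻¹, k = 0.390 L mol⁻¹ h⁻¹) At 30.0 h, alpha holds 0.144 M of decomposed reagent, with 32.0 % of its partner charge left. In the neighbour of eta charged with 0.18 M of partner, the quotient read at the larch peak and the two balances give 0.0725 M of target, which is 15.1 % of the substrate, and that neighbour stands at 11.6 % after 30.0 h.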